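**Retrosynthetic overview**

- Ring numbering: C1 ketone, C2 (CH2OH), C3 (=CH), C4 (CH2), C5 (quaternary, CH3 and side chain), C6 (enol-ester arm), C7 (acetonyl). The strategy rests on the quaternary C5 of the cycloheptenone, whose methyl group is cis to the C6 arm.
- Key disconnection: the C5 methyl is the CH2 of a cyclopropane laid across C4=C5 from the face of a C3 carbinol (cis to the C6 allyl group), then released by reductive opening of the derived cyclopropyl ketone.
- Precursor: cycloheptane-1,3-dione → vinylogous ester → Pd-catalysed decarboxylative asymmetric allylation (C6) → Stork–Danheiser introduction of the C5 chain → CBS reduction (C3 carbinol).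
- After the key step: C3→C1 carbonyl transposition (dehydrogenation, epoxidation, Wharton, oxidation), C7 methallylation, C2 hydroxymethylation, double ozonolysis, enol senecioylation, aldehyde-selective isopropenylation of the side chain, desilylation.
- Ring order: the seven-membered ring is bought; the only ring formed is the cyclopropane (step 6), which is opened again in step 8.

Key step: step 6

Remark: the sense of induction of the chiral ligands in steps 3 and 20 is assigned by analogy and the antipodal ligand is used if the first run shows the opposite sense; silyl ether 7 and anhydride 29 are taken as purchased.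

**Route**

Step 1
Reactants: 1 cycloheptane-1,3-dione
Product: 2 vinylogous ester 3-isobutoxycyclohept-2-en-1-one
Conditions: i-BuOH, p-TsOH (cat.), toluene, reflux, Dean–Stark
Reagents that add atoms: 2-methylpropan-1-ol, CC(C)CO
Why: Acid-catalysed enol etherification of the symmetric cyclic 1,3-dione with removal of water can give only this vinylogous ester.

Step 2
Reactants: 2 vinylogous ester; 3 allyl chloroformate
Product: 5 allyl 6-isobutoxycyclohepta-1,6-dien-1-yl carbonate, via lithium enolate 4 (not isolated)
Conditions: LDA, THF, −78 °C; TMEDA, then ClCO2allyl, −78 °C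
Reagents that add atoms: none
Why: Kinetic α'-deprotonation of the vinylogous ester followed by O-acylation of the cross-conjugated enolate with the hard chloroformate (enol carbonate formation) fixes the enolate regiochemistry for the next step.

Step 3
Reactants: 5 allyl enol carbonate
Product: 6 (R)-7-allyl-3-isobutoxycyclohept-2-en-1-one
Conditions: Pd2(dba)3·CHCl3 (2.5 mol%), ANDEN-phenyl Trost ligand (5.5 mol%, enantiomer giving the R product), 1,4-dioxane, rt
Reagents that add atoms: none
Why: Decarboxylative asymmetric allylic alkylation (Tsuji–Trost type): ionisation and loss of CO2 give a π-allyl-Pd/enolate pair that recombines regiospecifically at the α'-carbon inside the chiral ligand pocket, which sets the tertiary C6 centre under neutral conditions that should not epimerise it.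

Step 4
Reactants: 6 (R)-allyl vinylogous ester; 7 (3-bromopropoxy)(tert-butyl)dimethylsilane
Product: 10 (R)-4-allyl-3-[3-(tert-butyldimethylsilyloxy)propyl]cyclohept-2-en-1-one, via Grignard reagent 8 (not isolated), via tertiary carbinol 9 (not isolated)
Conditions: 7, Mg, THF; CeCl3, THF, −78 °C, then 6, −78 → 0 °C; pH 6.5 phosphate buffer; then dilute HCl, MeCN, 0 °C → rt
Reagents that add atoms: none
Why: Stork–Danheiser transposition: the cerium-modified Grignard reagent should add 1,2 to the carbonyl faster than it enolises it, and brief mild acid unmasks the enol ether and eliminates the tertiary carbinol to the β-substituted enone without touching the allyl-bearing centre.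

Step 5
Reactants: 10 (R)-enone
Product: 11 (1R,4R)-4-allyl-3-[3-(tert-butyldimethylsilyloxy)propyl]cyclohept-2-en-1-ol (hydroxyl cis to allyl)
Conditions: (S)-Me-CBS (0.2–1.0 equiv), catecholborane, toluene, −78 °C
Reagents that add atoms: none
Why: Corey–Bakshi–Shibata reduction: the oxazaborolidine binds the ketone with the alkenyl branch as the large group and delivers hydride 1,2 to one face, so the (R)-carbinol is set by the catalyst and not by the remote allyl centre, and catecholborane leaves the terminal alkene alone.

Step 6
Reactants: 11 (1R,4R)-cycloheptenol; 12 diiodomethane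
Product: 14 (1S,2R,6R,7S)-6-allyl-7-[3-(tert-butyldimethylsilyloxy)propyl]bicyclo[5.1.0]octan-2-ol (hydroxyl and cyclopropane CH2 and allyl on one face), via iodomethylzinc alkoxide 13 (not isolated)
Conditions: Et2Zn (2 equiv), CH2I2 (2–3 equiv), CH2Cl2, −20 → 0 °C; aq. NH4Cl
Reagents that add atoms: none
Why: Diethylzinc converts the C3 hydroxyl into a zinc alkoxide that exchanges with diiodomethane to the iodomethylzinc alkoxide 13, and this carbenoid transfers CH2 to the C4=C5 alkene through a butterfly transition state in which both new C–C bonds form in one concerted, stereospecific [2+1] addition. The closest known reaction is the hydroxyl-directed Simmons–Smith (Furukawa) cyclopropanation of cyclohex-2-enols and cyclohept-2-enols. The three-membered ring closes by this intramolecularly delivered suprafacial methylene transfer, so the bicyclo[5.1.0]octane is cis-fused. Both new stereocentres (C4 and the quaternary C5) are controlled by the C3 carbinol, which was itself set by the CBS catalyst, so the CH2 lands on the hydroxyl face, cis to the C6 allyl group. The step needs facial selectivity (syn to OH although the allyl group sits on the same face) and site selectivity over the terminal allyl alkene. The first should be secured by zinc-alkoxide delivery, which is syn for seven-membered allylic alcohols, and the second by the directing effect, the higher nucleophilicity of the trisubstituted alkene, a limited carbenoid charge and low temperature.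

Step 7
Reactants: 14 cyclopropyl carbinol
Product: 15 (1S,6R,7S)-6-allyl-7-[3-(tert-butyldimethylsilyloxy)propyl]bicyclo[5.1.0]octan-2-one
Conditions: Dess–Martin periodinane, NaHCO3, CH2Cl2, 0 °C → rt
Reagents that add atoms: none
Why: Dess–Martin oxidation of the secondary carbinol under buffered conditions should give the cyclopropyl ketone without acid-induced opening of the three-membered ring.

Step 8
Reactants: 15 cyclopropyl ketone
Product: 17 (3S,4R)-4-allyl-3-methyl-3-[3-(tert-butyldimethylsilyloxy)propyl]cycloheptan-1-one (methyl cis to allyl), via lithium enolate 16 (not isolated)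
Conditions: Li, NH3(l)/THF, −78 °C; solid NH4Cl
Reagents that add atoms: none
Why: Dissolving-metal reductive cleavage of a cyclopropyl ketone: the ketyl should break the external C4–CH2 bond, which overlaps best with the carbonyl π system and gives the primary rather than the tertiary carbanion, so the CH2 stays on C5 as the methyl group on the former carbinol face while the isolated alkene and silyl ether are inert.

Step 9
Reactants: 17 saturated ketone
Product: 18 (5S,6S)-5-allyl-6-methyl-6-[3-(tert-butyldimethylsilyloxy)propyl]cyclohept-2-en-1-one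
Conditions: IBX (1.5–2 equiv), DMSO/fluorobenzene, 65 °C
Reagents that add atoms: none
Why: IBX dehydrogenation of the ketone can only give the C1=C2 enone because the quaternary C5 offers no β-hydrogen on the other side, and limiting the oxidant should avoid the dienone.

Step 10
Reactants: 18 enone
Product: 19 2,3-epoxy ketone 5-allyl-4-methyl-4-[3-(tert-butyldimethylsilyloxy)propyl]-8-oxabicyclo[5.1.0]octan-2-one (epoxide face not defined)
Conditions: 30% H2O2, aq. NaOH, MeOH, 0 °C
Reagents that add atoms: hydrogen peroxide, OO
Why: Weitz–Scheffer nucleophilic epoxidation attacks only the enone alkene, and the epoxide configuration is irrelevant because both epoxide carbons lose their stereochemistry in steps 11 and 12.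

Step 11
Reactants: 19 epoxy ketone
Product: 20 (5S,6S)-6-allyl-5-methyl-5-[3-(tert-butyldimethylsilyloxy)propyl]cyclohept-2-en-1-ol (carbinol epimers)
Conditions: N2H4·H2O, AcOH (cat.), MeOH, 0 °C → rt, under argon
Reagents that add atoms: none
Why: Wharton transposition: the epoxy hydrazone fragments with loss of N2 to the allylic alcohol, which moves the oxygen from C3 to C1 and the alkene to C2=C3, and exclusion of air prevents diimide reduction of the allyl group.

Step 12
Reactants: 20 allylic alcohol
Product: 21 (5S,6S)-6-allyl-5-methyl-5-[3-(tert-butyldimethylsilyloxy)propyl]cyclohept-2-en-1-one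
Conditions: Dess–Martin periodinane, NaHCO3, CH2Cl2, rt
Reagents that add atoms: none
Why: Dess–Martin oxidation of the secondary allylic alcohol gives the C1 enone and converges both carbinol epimers.

Step 13
Reactants: 21 C1 enone; 22 3-bromo-2-methylprop-1-ene
Product: 24 (5S,6S,7S)-6-allyl-5-methyl-7-(2-methylallyl)-5-[3-(tert-butyldimethylsilyloxy)propyl]cyclohept-2-en-1-one, via lithium dienolate 23 (not isolated)
Conditions: LDA, THF, −78 °C; methallyl bromide, DMPU, −78 → −20 °C
Reagents that add atoms: none
Why: Kinetic α'-deprotonation gives the cross-conjugated enolate, whose alkylation by the reactive allylic bromide should occur on the face opposite the neighbouring C6 allyl group and the C5 methyl, setting C7 trans to C6, which is also expected to be the more stable epimer.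

Step 14
Reactants: 24 methallyl enone
Product: 25 (5S,6S,7S)-6-allyl-2-(hydroxymethyl)-5-methyl-7-(2-methylallyl)-5-[3-(tert-butyldimethylsilyloxy)propyl]cyclohept-2-en-1-one
Conditions: 37% aq. HCHO, DMAP (0.3 equiv), THF/H2O, rt
Reagents that add atoms: formaldehyde, C=O
Why: Morita–Baylis–Hillman reaction: conjugate addition of the catalyst at the unsubstituted C3 gives the C2 enolate that adds to formaldehyde, and loss of the catalyst restores the enone with the hydroxymethyl group at C2.

Step 15
Reactants: 25 hydroxymethyl enone
Product: 26 tert-butyldiphenylsilyl ether of 25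
Conditions: TBDPSCl, imidazole, CH2Cl2, 0 °C → rt
Reagents that add atoms: tert-butyl(chloro)diphenylsilane, CC(C)(C)[Si](Cl)(c1ccccc1)c1ccccc1
Why: Silylation of the primary alcohol with the more robust TBDPS group allows the alkyl TBS ether to be removed later in its presence.

Step 16
Reactants: 26 TBDPS ether
Product: 28 keto aldehyde with 2-oxoethyl at C6 and 2-oxopropyl at C7, via bis-ozonide 27 (not isolated)
Conditions: O3, CH2Cl2, −78 °C (Sudan Red 7B end point); PPh3, −78 °C → rt
Reagents that add atoms: ozone, [O-][O+]=O
Why: Ozonolysis: the mono- and 1,1-disubstituted alkenes react much faster with ozone than the electron-poor enone alkene, so indicator-controlled ozonolysis and phosphine reduction should give the C6 acetaldehyde arm and the C7 acetonyl group in one operation.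

Step 17
Reactants: 28 keto aldehyde; 29 3-methylbut-2-enoic anhydride
Product: 30 (E)-enol 3-methylbut-2-enoate of 28
Conditions: DMAP, Et3N, CH2Cl2, rt → 40 °C
Reagents that add atoms: none
Why: Enol esterification of an aldehyde: under amine/DMAP soft enolisation only the aldehyde, which is more acidic than the two ketones, should be enolised and O-acylated, and the E isomer is expected to predominate because the Z isomer would press the acyloxy group against the branched C6.

Step 18
Reactants: 30 enol ester
Product: 31 primary alcohol (3-hydroxypropyl chain at C5)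
Conditions: HF·pyridine, pyridine, THF, 0 °C
Reagents that add atoms: none
Why: Buffered HF·pyridine desilylation cleaves the primary alkyl TBS ether much faster than the TBDPS ether and should not touch the enol ester.

Step 19
Reactants: 31 primary alcohol
Product: 32 side-chain aldehyde (3-oxopropyl chain at C5)
Conditions: Dess–Martin periodinane, NaHCO3, CH2Cl2, 0 °C
Reagents that add atoms: none
Why: Dess–Martin oxidation is mild and non-basic, so the enol ester, the 1,4-diketone and the C7 centre should be unaffected.

Step 20
Reactants: 32 side-chain aldehyde; 33 2-bromopropene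
Product: 35 (R)-isopropenyl carbinol (TBDPS ether of the target), via isopropenylchromium dichloride 34 (not isolated)
Conditions: CrCl2 (4 equiv), NiCl2 (cat.), chiral oxazoline–sulfonamide ligand (enantiomer giving the R carbinol), Et3N, THF, rt
Reagents that add atoms: none
Why: Asymmetric Nozaki–Hiyama–Kishi reaction: the alkenylchromium(III) species adds only to the aldehyde in the presence of the ketones, the enone and the esters, and the chiral sulfonamide ligand on chromium sets the (R)-carbinol by reagent control.

Step 21
Reactants: 35 TBDPS ether of the target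
Product: 36 CNP0257974.1
Conditions: HF·pyridine, THF, 0 °C → rt
Reagents that add atoms: none
Why: Desilylation with HF·pyridine removes the remaining TBDPS ether under mildly acidic conditions that the enol ester, the two allylic alcohols and the 1,4-diketone should tolerate.

**Compound list**

1 | cycloheptane-1,3-dione | O=C1CCCCC(=O)C1 | starting material
2 | 3-isobutoxycyclohept-2-en-1-one | O=C1C=C(OCC(C)C)CCCC1 | intermediate
3 | allyl chloroformate | C=CCOC(=O)Cl | starting material
4 | lithium α'-enolate of 2 | [Li+].[O-]C1=CCCCC(OCC(C)C)=C1 | intermediate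
5 | allyl 6-isobutoxycyclohepta-1,6-dien-1-yl carbonate | C=CCOC(=O)OC1=CCCCC(OCC(C)C)=C1 | intermediate
6 | (R)-7-allyl-3-isobutoxycyclohept-2-en-1-one | O=C1C=C(OCC(C)C)CCC[C@@H]1CC=C | intermediate
7 | (3-bromopropoxy)(tert-butyl)dimethylsilane | CC(C)(C)[Si](C)(C)OCCCBr | starting material
8 | 3-(tert-butyldimethylsilyloxy)propylmagnesium bromide | CC(C)(C)[Si](C)(C)OCCC[Mg]Br | intermediate
9 | (7R)-7-allyl-3-isobutoxy-1-[3-(tert-butyldimethylsilyloxy)propyl]cyclohept-2-en-1-ol (C1 epimers) | CC(C)(C)[Si](C)(C)OCCCC1(O)C=C(OCC(C)C)CCC[C@@H]1CC=C | intermediate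
10 | (R)-4-allyl-3-[3-(tert-butyldimethylsilyloxy)propyl]cyclohept-2-en-1-one | CC(C)(C)[Si](C)(C)OCCCC1=CC(=O)CCC[C@@H]1CC=C | intermediate
11 | (1R,4R)-4-allyl-3-[3-(tert-butyldimethylsilyloxy)propyl]cyclohept-2-en-1-ol | CC(C)(C)[Si](C)(C)OCCCC1=C[C@H](O)CCC[C@@H]1CC=C | intermediate
12 | diiodomethane | ICI | starting material
13 | iodomethylzinc alkoxide of 11 | CC(C)(C)[Si](C)(C)OCCCC1=C[C@H](O[Zn]CI)CCC[C@@H]1CC=C | intermediate
14 | (1S,2R,6R,7S)-6-allyl-7-[3-(tert-butyldimethylsilyloxy)propyl]bicyclo[5.1.0]octan-2-ol | CC(C)(C)[Si](C)(C)OCCC[C@@]12C[C@@H]1[C@H](O)CCC[C@@H]2CC=C | intermediate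
15 | (1S,6R,7S)-6-allyl-7-[3-(tert-butyldimethylsilyloxy)propyl]bicyclo[5.1.0]octan-2-one | CC(C)(C)[Si](C)(C)OCCC[C@@]12C[C@@H]1C(=O)CCC[C@@H]2CC=C | intermediate
16 | lithium enolate of 17 (C3–C4 enolate) | CC(C)(C)[Si](C)(C)OCCC[C@@]1(C)C=C([O-])CCC[C@@H]1CC=C.[Li+] | intermediate
17 | (3S,4R)-4-allyl-3-methyl-3-[3-(tert-butyldimethylsilyloxy)propyl]cycloheptan-1-one | CC(C)(C)[Si](C)(C)OCCC[C@@]1(C)CC(=O)CCC[C@@H]1CC=C | intermediate
18 | (5S,6S)-5-allyl-6-methyl-6-[3-(tert-butyldimethylsilyloxy)propyl]cyclohept-2-en-1-one | CC(C)(C)[Si](C)(C)OCCC[C@@]1(C)CC(=O)C=CC[C@@H]1CC=C | intermediate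
19 | 5-allyl-4-methyl-4-[3-(tert-butyldimethylsilyloxy)propyl]-8-oxabicyclo[5.1.0]octan-2-one (epoxide face not defined) | CC(C)(C)[Si](C)(C)OCCC[C@@]1(C)CC(=O)C2OC2C[C@@H]1CC=C | intermediate
20 | (5S,6S)-6-allyl-5-methyl-5-[3-(tert-butyldimethylsilyloxy)propyl]cyclohept-2-en-1-ol (C1 epimers) | CC(C)(C)[Si](C)(C)OCCC[C@@]1(C)CC=CC(O)C[C@@H]1CC=C | intermediate
21 | (5S,6S)-6-allyl-5-methyl-5-[3-(tert-butyldimethylsilyloxy)propyl]cyclohept-2-en-1-one | CC(C)(C)[Si](C)(C)OCCC[C@@]1(C)CC=CC(=O)C[C@@H]1CC=C | intermediate
22 | 3-bromo-2-methylprop-1-ene (methallyl bromide) | C=C(C)CBr | starting material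
23 | lithium α'-dienolate of 21 | CC(C)(C)[Si](C)(C)OCCC[C@@]1(C)CC=CC([O-])=C[C@@H]1CC=C.[Li+] | intermediate
24 | (5S,6S,7S)-6-allyl-5-methyl-7-(2-methylallyl)-5-[3-(tert-butyldimethylsilyloxy)propyl]cyclohept-2-en-1-one | CC(C)(C)[Si](C)(C)OCCC[C@@]1(C)CC=CC(=O)[C@@H](CC(C)=C)[C@@H]1CC=C | intermediate
25 | (5S,6S,7S)-6-allyl-2-(hydroxymethyl)-5-methyl-7-(2-methylallyl)-5-[3-(tert-butyldimethylsilyloxy)propyl]cyclohept-2-en-1-one | CC(C)(C)[Si](C)(C)OCCC[C@@]1(C)CC=C(CO)C(=O)[C@@H](CC(C)=C)[C@@H]1CC=C | intermediate
26 | tert-butyldiphenylsilyl ether of 25 | CC(C)(C)[Si](C)(C)OCCC[C@@]1(C)CC=C(CO[Si](c2ccccc2)(c2ccccc2)C(C)(C)C)C(=O)[C@@H](CC(C)=C)[C@@H]1CC=C | intermediate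
27 | bis(1,2,4-trioxolane) of 26 (ozonides of the allyl and methallyl alkenes) | CC(C)(C)[Si](C)(C)OCCC[C@@]1(C)CC=C(CO[Si](c2ccccc2)(c2ccccc2)C(C)(C)C)C(=O)[C@@H](CC3(C)OCOO3)[C@@H]1CC4OCOO4 | intermediate
28 | (5S,6S,7S)-2-[(tert-butyldiphenylsilyloxy)methyl]-5-methyl-6-(2-oxoethyl)-7-(2-oxopropyl)-5-[3-(tert-butyldimethylsilyloxy)propyl]cyclohept-2-en-1-one | CC(C)(C)[Si](C)(C)OCCC[C@@]1(C)CC=C(CO[Si](c2ccccc2)(c2ccccc2)C(C)(C)C)C(=O)[C@@H](CC(C)=O)[C@@H]1CC=O | intermediate
29 | 3-methylbut-2-enoic anhydride (senecioic anhydride) | CC(C)=CC(=O)OC(=O)C=C(C)C | starting material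
30 | (E)-enol 3-methylbut-2-enoate of 28 | CC(C)(C)[Si](C)(C)OCCC[C@@]1(C)CC=C(CO[Si](c2ccccc2)(c2ccccc2)C(C)(C)C)C(=O)[C@@H](CC(C)=O)[C@@H]1/C=C/OC(=O)C=C(C)C | intermediate
31 | primary alcohol from 30 (3-hydroxypropyl chain at C5) | OCCC[C@@]1(C)CC=C(CO[Si](c2ccccc2)(c2ccccc2)C(C)(C)C)C(=O)[C@@H](CC(C)=O)[C@@H]1/C=C/OC(=O)C=C(C)C | intermediate
32 | side-chain aldehyde (3-oxopropyl chain at C5) | O=CCC[C@@]1(C)CC=C(CO[Si](c2ccccc2)(c2ccccc2)C(C)(C)C)C(=O)[C@@H](CC(C)=O)[C@@H]1/C=C/OC(=O)C=C(C)C | intermediate
33 | 2-bromopropene | C=C(C)Br | starting material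
34 | isopropenylchromium(III) dichloride | C=C(C)[Cr](Cl)Cl | intermediate
35 | TBDPS ether of the target with the (R)-isopropenyl carbinol | C=C(C)[C@H](O)CC[C@@]1(C)CC=C(CO[Si](c2ccccc2)(c2ccccc2)C(C)(C)C)C(=O)[C@@H](CC(C)=O)[C@@H]1/C=C/OC(=O)C=C(C)C | intermediate
36 | CNP0257974.1 | C=C(C)[C@H](O)CC[C@@]1(C)CC=C(CO)C(=O)[C@@H](CC(C)=O)[C@@H]1/C=C/OC(=O)C=C(C)C | target

**Step count**

Total step count: 21. Longest linear sequence: 21 steps (from 1; compounds 3, 7, 12, 22, 29 and 33 are bought).

**Steps most likely to fail**

Step 17 (enol senecioylation). The enol acylation may give poor E/Z control, the aldehyde may undergo intramolecular aldol addition to the acetonyl ketone before it is acylated, and the senecioyl unit may deconjugate under amine base. The fallback sets out from 26 and comes back at 30; it builds the E enol ester by C–O coupling instead of enolisation. A terminal-alkene-selective Ru–H isomerisation would convert the allyl group of 26 into a prop-1-enyl group to give the propenyl compound F2. Ozonolysis with PPh3 work-up would then cleave the propenyl and methallyl alkenes to the C6 carbaldehyde bearing the C7 acetonyl group F3. Takai-type boryl olefination (Cl2CHBpin, CrCl2, LiI, THF), which is aldehyde-selective, should give the (E)-alkenyl pinacolboronate F4, and KHF2 in aqueous methanol the potassium (E)-alkenyltrifluoroborate F5. Copper-mediated oxidative coupling of F5 with 3-methylbut-2-enoic acid (Cu(OAc)2, DMAP, 4 Å MS, air; Chan–Lam type) should then give 30 with retention of the alkene geometry.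

Step 6 (directed cyclopropanation). The carbenoid may be delivered with poor facial selectivity because the C6 allyl group lies on the hydroxyl face, or it may also attack the terminal alkene. The fallback sets out from 6 and comes back at 17; it reverses the order in which the two C5 substituents are introduced, so no cyclopropane is needed. Addition of MeMgBr/CeCl3 to 6 and mild acid (Stork–Danheiser) would give (R)-4-allyl-3-methylcyclohept-2-en-1-one F1. Copper-catalysed conjugate addition of Grignard reagent 8 to F1 (CuBr·SMe2, TMSCl, THF, −78 °C, then hydrolysis of the silyl enol ether) should place the chain anti to the neighbouring allyl group, so the methyl ends up cis to it, which is ketone 17.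

Step 20 (asymmetric NHK). Reagent control at a carbinol remote from all other stereocentres may be poor, giving an inseparable epimer mixture, or the vinyl bromide may couple sluggishly. The fallback sets out from 32 and comes back at 35; it replaces reagent-controlled addition by kinetic resolution. A ligand-free NHK coupling of 32 with 33 (CrCl2, NiCl2 cat., DMF) would give the carbinol epimer mixture F6. Sharpless kinetic resolution (Ti(OiPr)4, L-(+)-DIPT, t-BuOOH, 4 Å MS, CH2Cl2, −20 °C) should epoxidise the (S)-carbinol epimer faster and leave the (R)-epimer 35, which is separated from the epoxy alcohol by chromatography.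

**Further compounds**

F1 | step 6 | (R)-4-allyl-3-methylcyclohept-2-en-1-one | CC1=CC(=O)CCC[C@@H]1CC=C
F2 | step 17 | prop-1-enyl isomer of 26 (alkene geometry not defined) | CC(C)(C)[Si](C)(C)OCCC[C@@]1(C)CC=C(CO[Si](c2ccccc2)(c2ccccc2)C(C)(C)C)C(=O)[C@@H](CC(C)=C)[C@@H]1C=CC
F3 | step 17 | C6 carbaldehyde with C7 acetonyl group | CC(C)(C)[Si](C)(C)OCCC[C@@]1(C)CC=C(CO[Si](c2ccccc2)(c2ccccc2)C(C)(C)C)C(=O)[C@@H](CC(C)=O)[C@@H]1C=O
F4 | step 17 | (E)-alkenyl pinacolboronate at C6 | CC(C)(C)[Si](C)(C)OCCC[C@@]1(C)CC=C(CO[Si](c2ccccc2)(c2ccccc2)C(C)(C)C)C(=O)[C@@H](CC(C)=O)[C@@H]1/C=C/B3OC(C)(C)C(C)(C)O3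
F5 | step 17 | potassium (E)-alkenyltrifluoroborate at C6 | CC(C)(C)[Si](C)(C)OCCC[C@@]1(C)CC=C(CO[Si](c2ccccc2)(c2ccccc2)C(C)(C)C)C(=O)[C@@H](CC(C)=O)[C@@H]1/C=C/[B-](F)(F)F.[K+]
F6 | step 20 | carbinol epimer mixture of 35 | C=C(C)C(O)CC[C@@]1(C)CC=C(CO[Si](c2ccccc2)(c2ccccc2)C(C)(C)C)C(=O)[C@@H](CC(C)=O)[C@@H]1/C=C/OC(=O)C=C(C)C
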